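A substrate charge of 0.56 M in the cedar flask cannot take more than a third of the 1.68 M of partner, since the two meet one to one. So [partner] may be frozen near its charge, the pseudo-first-order picture, and the question becomes how far the first step goes.

| flask | substrate | partner | remark | time |
|---|---|---|---|---|
| cedar | 0.56 M | 1.68 M | the very flask that is asked about, followed so far |  |
| oak | 0.38 M | 1.68 M | run made earlier |  |
| flask | 0.56 M | 1.68 M |  | 15 min |

cedar run (percent of the substrate charged)

| time / s | target / % | intermediate A / % |
|---|---|---|
| 20.0 | 1 | 8 |
| 40.0 | 0 | 8 |
| 50.0 | 0 | 7 |
| 80.0 | 0 | 13 |

oak run (percent of the substrate charged)

| time / min | target / % | intermediate A / % |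
|---|---|---|
| 0.500 | 0 | 8 |
| 1.00 | 1 | 8 |
| 2.50 | 0 | 17 |
| 6.00 | 0 | 24 |

(standard deviation of a reading: 1.5 percentage points)

- the earlier runs were read with a standard deviation of 1.5 percentage points
- reactions considered so far: intermediate A <-> intermediate B; substrate + partner <-> intermediate A; intermediate B <-> target
- the reaction counts as stopped when no species that holds the substrate changes by six tenths of a point or more over the second half of the time

1. the state of affairs at 15 min: stopped, and by what, or still going (it is still moving / the partner has run out first / forward and back rates have come level / all of the substrate has reacted)
2. the target standing at 15 min, as a percentage of the substrate charged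
3. the intermediate A standing at 15 min, as a percentage of the substrate charged

Two of us argue at the board. The first says that intermediate A has nearly arrived: the oak run climbed to 24 % by 6.00 min, the first step is coming level, and the cedar flask will stand still at 15 min. The second says that the readings stop too soon to show this.

For intermediate A, I side with the first. The target reads at noise level and intermediate B goes unread, so I count the rest of the oak charge as substrate. The last oak reading then gives 0.199 M⁻¹ for the binding quotient Q, [intermediate A] over [substrate][partner], and it carries the scatter of that reading. Counted the same way, the share of the cedar charge in intermediate A is Q[partner]/(1+Q[partner]). With [partner] frozen at its charge this is 25.0 %. That share takes [partner] down to 1.54 M, and the same quotient then gives 23.4 %. For the target I have just the readings, which stay within the scatter.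

The forecast is the second's: it is still moving, on the ground that a leak onward “probably keeps something moving”, with target 1 % and intermediate A 26 %, higher than my 23.4 %.

The cedar flask at 15 min: it is still moving, with target 2.33 % and intermediate A 22.1 %.

    intermediate A ⇌ intermediate B (K = 0.570, k = 0.0390 min⁻¹)
    substrate + partner ⇌ intermediate A (K = 0.220 M⁻¹, k = 0.0910 M⁻¹ min⁻¹)
    intermediate B ⇌ target (K = 0.370, k = 2.30 min⁻¹)

The second has the state right, it is still moving: cedar substrate falls from 72.6 % at 7.50 min to 69.2 % at 15.0 min, a drop of 3.4 percentage points. The first's view holds for intermediate A, which stands at 22.8 %, then 22.1 %, and 20.6 % at 150 min. With 90 % of the partner left, Q predicts [intermediate A]/[substrate] of 0.301, and the cedar flask shows 0.319. The neighbour with 2.2 M of substrate has 0.764 equiv of partner, and its [partner] does not stay near its charge: 67 % of its partner remains. Q on that partner predicts 0.224; the neighbour holds 18.0 % of intermediate A against 75 % of substrate, a ratio of 0.240.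

The data are simulated with constants of no real substance.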